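I have no constants for this flask yet, so I build one rate number from the runs and keep the books in shares of the charge.

| flask | starting material | coupling partner | free catalyst | time |
|---|---|---|---|---|
| birch | 0.200 M | 0.500 M | 0.00100 M |  |
| cedar | 0.200 M | 0.500 M | 5.00 × 10⁻⁴ M |  |
| oak | 0.200 M | 1.00 M | 0.00100 M |  |
| ash | 0.100 M | 0.500 M | 0.00100 M |  |
| elm | 0.200 M | 0.500 M | 2.90 × 10⁻⁴ M | 12 min |

| run | time / min | [target] / M |
|---|---|---|
| birch run | 0.48 | 0.0033 |
| birch run | 0.76 | 0.0055 |
| birch run | 1.2 | 0.0089 |
| birch run | 1.9 | 0.0133 |
| birch run | 3.0 | 0.0232 |
| birch run | 4.8 | 0.0364 |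
| birch run | 7.6 | 0.0562 |
| birch run | 12 | 0.0894 |
| cedar run | 0.48 | 0.0012 |
| cedar run | 0.76 | 0.0031 |
| cedar run | 1.2 | 0.0032 |
| cedar run | 1.9 | 0.0077 |
| cedar run | 3.0 | 0.0112 |
| cedar run | 4.8 | 0.0175 |
| cedar run | 7.6 | 0.0270 |
| cedar run | 12 | 0.0436 |
| oak run | 0.48 | 0.0060 |
| oak run | 0.76 | 0.0085 |
| oak run | 1.2 | 0.0144 |
| oak run | 1.9 | 0.0229 |
| oak run | 3.0 | 0.0357 |
| oak run | 4.8 | 0.0571 |
| oak run | 7.6 | 0.0914 |
| oak run | 12 | 0.1394 |
| ash run | 0.48 | 0.0050 |
| ash run | 0.76 | 0.0068 |
| ash run | 1.2 | 0.0103 |
| ash run | 1.9 | 0.0169 |
| ash run | 3.0 | 0.0235 |
| ash run | 4.8 | 0.0378 |
| ash run | 7.6 | 0.0561 |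
| ash run | 12 | 0.0775 |

(readings scatter by 6 × 10⁻⁴ M)

- Overall: starting material + coupling partner -> target, with free catalyst as catalyst.
- Constant volume, constant temperature.
- What is held in complexes is read along with the free species.
- "The second partner" is coupling partner.
- An order is taken over about fifteen percent of the charge, up and down.

* reaction order in [free catalyst] at the outset, round the charge of the birch run, defined at two percent of the starting material turned into target
* reaction order in [coupling partner] at the outset, round the charge of the birch run, defined at two percent of the starting material turned into target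
* target in the elm run at 12 min, as a share of the starting material charged

1. The limiting reagent is the starting material: in the birch run the coupling partner is charged at 2.50 times its amount. I book against the starting material, and what the catalyst holds stays in the unturned entry, as the readings do not separate it.

2. The birch ledger at 12 min shows 44.7% as target and 55.3% unturned, which closes the books. Target per charged catalyst per minute, averaged from the start, is 7.45 min⁻¹ at that birch reading. The birch reading at 3.0 min gives 7.73 min⁻¹ by the same reckoning, with a scatter of 2.59%.

3. The cedar ledger at 12 min shows 21.8% as target, which gives 7.27 min⁻¹ per charged catalyst. My zero of the scale is the symmetric case, where each catalyst works like any other and cedar over birch reads 1. The reading is 0.976, so across this halving of the catalyst the order reads 1.04.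

4. I carry the mean of the two as the turnover frequency, target made per charged catalyst per minute, 7.36 min⁻¹. With the starting material and the coupling partner held at the birch charge, I reckon the share turned as this number times the catalyst loading times the time.

5. For the coupling partner, oak over birch at 3.0 min gives an order of 0.622. That is an average over the doubling, not the local order round the birch charge, so I hold it as a reading.

6. The elm loading is 0.145% of the starting material, lower than in the cedar run, so this step leaves the tested range. My elm ledger at 12 min books 12.8% as target and 87.2% unturned.

The forecast gives 1.04 in free catalyst, 0.75 in coupling partner and 12.5% for elm. Its partner order is higher than my average, and its elm share is lower than mine. It warns: “This is an extrapolation, and a small catalyst loss would lower it.”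

The flask gives 1.0 in free catalyst, 0.77 in coupling partner and 12.7% for elm at 12 min, and the cedar run goes at 0.50 of the birch rate where both have made the same amount.

    free catalyst + starting material ⇌ catalyst-substrate complex, settled at all times (2.270 L mol⁻¹)
    catalyst-substrate complex + coupling partner ⇌ ternary complex, settled at all times (7.050 L mol⁻¹)
    ternary complex → target + free catalyst (49.80 min⁻¹)
    free catalyst + coupling partner ⇌ idle catalyst-reagent complex, settled at all times (1.970 L mol⁻¹)
    catalyst-substrate complex + starting material ⇌ doubly bound catalyst, settled at all times (76.70 L mol⁻¹)

The elm ledger closes at 12.7% target and 87.3% unturned, so its own turnover frequency, averaged over the 12 min, is 7.31 min⁻¹ against the carried 7.36 min⁻¹. On the cedar run, the carried number puts 0.5 of the charge at 27.2 min, and the flask reaches it at 27.1 min.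

All runs were computed from invented constants.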